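The 2,3-dihydrobenzofuran ring (O1, C2, C3, C3a, C7a) is cut into the C=O group of O-benzylvanillin and the three-atom unit C3–C3a–C7a of ring A. The plan exploits that C7a stands para to C5, the arene carbon that later bears the CH2 link to the lactone. With a methyl ester on C5, a C7a–F bond is open to SNAr, while C3 is the gamma carbon of an (E)-cinnamyl boronate. One operation, catalytic asymmetric allylboration followed by base, forms C2–C3 and O1–C7a. Its precursor is an acyclic fluoroaryl allylboronate, whose vinyl remnant masks CH2OH. Lactone alkylation and a late anti-aldol reaction complete the target.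

Key step: step 4

Remark: the facial senses of (R)-TRIP (Re face of the aldehyde) and of the (R,R)-Et-DuPhos rhodium catalyst ((S)-succinate) are taken over from the parent crotyl boronates and itaconates; both catalysts are available in either mirror-image form.

Step 1
Reactants: 1 methyl 4-fluoro-3-methoxybenzoate
Product: 2 methyl 4-fluoro-3-methoxy-5-(4,4,5,5-tetramethyl-1,3,2-dioxaborolan-2-yl)benzoate
Conditions: [Ir(OMe)(cod)]2 (cat.), 4,4'-di-tert-butyl-2,2'-bipyridine (cat.), B2pin2, THF, 80 °C
Reagents that add atoms: bis(pinacolato)diboron, CC1(C)OB(OC1(C)C)B1OC(C)(C)C(C)(C)O1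
Why: Iridium-catalysed aromatic C–H borylation is governed by sterics, so only C5–H (flanked by the small fluorine and by H) should react, because C2–H lies between ester and methoxy and C6–H is ortho to the ester.

Step 2
Reactants: 2 aryl boronate from step 1; 3 vinyl bromide
Product: 4 methyl 3-ethenyl-4-fluoro-5-methoxybenzoate
Conditions: Pd(dppf)Cl2 (cat.), K3PO4, THF/H2O, 60 °C, sealed vessel
Reagents that add atoms: none
Why: Suzuki–Miyaura coupling of an aryl boronate with a vinyl halide, in which the ester and the C–F bond are inert to zerovalent palladium.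

Step 3
Reactants: 4 methyl 3-ethenyl-4-fluoro-5-methoxybenzoate; 5 allylboronic acid pinacol ester
Product: 6 methyl 4-fluoro-3-methoxy-5-[(E)-3-(4,4,5,5-tetramethyl-1,3,2-dioxaborolan-2-yl)prop-1-enyl]benzoate
Conditions: second-generation Hoveyda–Grubbs catalyst (cat.), excess 5, CH2Cl2, 40 °C
Reagents that add atoms: none
Why: Olefin cross-metathesis of a slowly dimerising electron-poor styrene with an excess of the allyl boronate should give the conjugated (E)-alkene under thermodynamic control, driven by loss of ethylene.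

Step 4
Reactants: 6 (E)-cinnamyl-type boronate from step 3; 7 4-(benzyloxy)-3-methoxybenzaldehyde
Product: 9 methyl (2R,3S)-2-[4-(benzyloxy)-3-methoxyphenyl]-3-ethenyl-7-methoxy-2,3-dihydro-1-benzofuran-5-carboxylate (2,3-cis), via O-boryl anti adduct 8 (not isolated)
Conditions: (R)-TRIP [(R)-3,3'-bis(2,4,6-triisopropylphenyl)-1,1'-binaphthyl-2,2'-diyl hydrogen phosphate] (5 mol %), 4 Å MS, toluene, −30 to 0 °C; then THF, KOt-Bu, −20 to 23 °C, same flask
Reagents that add atoms: none
Why: The chiral phosphoric acid hydrogen-bonds to a boronate oxygen and to the formyl hydrogen, and allyl transfer from 6 to 7 runs through a closed chair (Zimmerman–Traxler type) transition state that forms C2–C3; KOt-Bu then takes the boron off the oxygen, and the alkoxide attacks C7a, para to the ester, and expels fluoride by addition–elimination, which forms O1–C7a. Both halves are known reaction types, namely the Brønsted-acid-catalysed asymmetric allylboration of aromatic aldehydes by gamma-substituted allyl pinacol boronates and the intramolecular SNAr etherification of activated fluoroarenes. The only ring closed is the five-membered dihydrofuran ring, by 5-exo-trig attack on C7a through a Meisenheimer adduct. C2 (R) is set by the catalyst, which exposes the Re face of the aldehyde, and C3 follows from the (E)-geometry of 6 in the chair (anti adduct, hence a 2,3-cis ring), while the carbinol C–O bond is never broken, so C2 passes into the ring with retention. The step needs a C–C bond formation that cannot revert under base, which an allyl rather than an enolate nucleophile secures, and attack of the alkoxide on C–F rather than on an ester, which the para ester, the ortho side chain and the five-membered transition state secure. The cis relation at C3 is temporary and is corrected under control of C2 in step 12.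

Step 5
Reactants: 9 cis-3-ethenyl dihydrobenzofuran ester from step 4
Product: 10 [(2R,3S)-2-[4-(benzyloxy)-3-methoxyphenyl]-3-ethenyl-7-methoxy-2,3-dihydro-1-benzofuran-5-yl]methanol
Conditions: i-Bu2AlH, CH2Cl2, −78 to 0 °C; aq. potassium sodium tartrate
Reagents that add atoms: none
Why: Hydride reduction of the ester to the benzylic alcohol leaves the alkene, the aryl ethers and both stereocentres untouched.

Step 6
Reactants: 10 benzylic alcohol from step 5
Product: 11 (2R,3S)-2-[4-(benzyloxy)-3-methoxyphenyl]-5-(bromomethyl)-3-ethenyl-7-methoxy-2,3-dihydro-1-benzofuran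
Conditions: CBr4, PPh3, CH2Cl2, 0 °C
Reagents that add atoms: tetrabromomethane, BrC(Br)(Br)Br
Why: The Appel reaction converts the primary benzylic alcohol under neutral conditions, which spares the acid-labile benzylic C2–O1 bond.

Step 7
Reactants: 12 5-bromovanillin (3-bromo-4-hydroxy-5-methoxybenzaldehyde)
Product: 13 4-(benzyloxy)-3-bromo-5-methoxybenzaldehyde
Conditions: BnBr, K2CO3, DMF, 23 °C
Reagents that add atoms: benzyl bromide, BrCc1ccccc1
Why: Williamson ether synthesis on the acidic phenol protects ring B for all later base-mediated steps.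

Step 8
Reactants: 13 4-(benzyloxy)-3-bromo-5-methoxybenzaldehyde; 14 dimethyl succinate
Product: 15 (3E)-4-[4-(benzyloxy)-3-bromo-5-methoxyphenyl]-3-(methoxycarbonyl)but-3-enoic acid
Conditions: NaOMe, MeOH, reflux; then aq. HCl
Reagents that add atoms: none
Why: The Stobbe condensation proceeds through a paraconic lactone whose base-induced opening gives the (E)-arylidene half-ester.

Step 9
Reactants: 15 Stobbe half-ester from step 8
Product: 16 (3S)-4-[4-(benzyloxy)-3-bromo-5-methoxyphenyl]-3-(methoxycarbonyl)butanoic acid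
Conditions: [Rh(cod)((R,R)-Et-DuPhos)]BF4 (cat.), H2 (5 bar), MeOH, 23 °C
Reagents that add atoms: none
Why: In this asymmetric hydrogenation of an itaconate-type half-ester the alkene and the carboxyl group chelate monovalent rhodium, the ligand sets the future lactone C4 as (S), and C–Br and O-benzyl are not touched by this catalyst.

Step 10
Reactants: 16 (S)-half-ester from step 9
Product: 18 (4S)-4-[[4-(benzyloxy)-3-bromo-5-methoxyphenyl]methyl]oxolan-2-one, via hydroxy acid 17 (not isolated)
Conditions: KOH, EtOH; CaCl2, NaBH4, −10 to 23 °C; then aq. HCl, 23 °C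
Reagents that add atoms: none
Why: Calcium borohydride reduces the ester but not the carboxylate, and acidification lactonises the gamma-hydroxy acid without touching the stereocentre.

Step 11
Reactants: 18 (S)-benzylbutyrolactone from step 10; 11 benzylic bromide from step 6
Product: 19 (3S,4S)-4-[[4-(benzyloxy)-3-bromo-5-methoxyphenyl]methyl]-3-[[(2R,3S)-2-[4-(benzyloxy)-3-methoxyphenyl]-3-ethenyl-7-methoxy-2,3-dihydro-1-benzofuran-5-yl]methyl]oxolan-2-one
Conditions: LiN(SiMe3)2, THF, −78 °C; then 11, −78 to −20 °C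
Reagents that add atoms: none
Why: Enolate alkylation of a beta-substituted gamma-butyrolactone takes place anti to the C4 benzyl group and so sets C3 as (S), trans, by substrate control.

Step 12
Reactants: 19 trans-dibenzyl lactone from step 11
Product: 22 (3S,4S)-4-[[4-(benzyloxy)-3-bromo-5-methoxyphenyl]methyl]-3-[[(2R,3S)-2-[4-(benzyloxy)-3-methoxyphenyl]-3-(hydroxymethyl)-7-methoxy-2,3-dihydro-1-benzofuran-5-yl]methyl]oxolan-2-one (2,3-trans), via cis-aldehyde 20 (not isolated), via trans-aldehyde 21 (not isolated)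
Conditions: OsO4 (cat.), NaIO4, 2,6-lutidine, dioxane/H2O, 23 °C; extraction; DBU, CH2Cl2, 23 °C; then NaBH4, MeOH, 0 °C
Reagents that add atoms: sodium periodate, [Na+].[O-]I(=O)(=O)=O (terminal source of the new oxygen atom, passed on by osmium tetroxide, O=[Os](=O)(=O)=O)
Why: Lemieux–Johnson cleavage gives the cis-aldehyde, DBU equilibrates the enolisable C3 to the more stable 2,3-trans aldehyde under control of C2 (ring opening by loss of aryloxide is disfavoured because the ring C2–O1 bond lies nearly orthogonal to the enolate orbital), and NaBH4 reduces the aldehyde far faster than the lactone.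

Step 13
Reactants: 23 (4S)-3-acetyl-4-benzyl-1,3-oxazolidin-2-one
Product: 24 (4S)-4-benzyl-3-[1-(trimethylsilyloxy)ethenyl]-1,3-oxazolidin-2-one
Conditions: TMSOTf, Et3N, CH2Cl2, 0 °C
Reagents that add atoms: trimethylsilyl trifluoromethanesulfonate, C[Si](C)(C)OS(=O)(=O)C(F)(F)F
Why: Soft enolisation and O-silylation of the imide gives the silyl ketene N,O-acetal without touching the auxiliary stereocentre.

Step 14
Reactants: 22 aryl bromide from step 12; 24 silyl enolate from step 13
Product: 25 (4S)-4-benzyl-3-[[2-(benzyloxy)-3-methoxy-5-[[(3S,4S)-4-[[(2R,3S)-2-[4-(benzyloxy)-3-methoxyphenyl]-3-(hydroxymethyl)-7-methoxy-2,3-dihydro-1-benzofuran-5-yl]methyl]-5-oxooxolan-3-yl]methyl]phenyl]acetyl]-1,3-oxazolidin-2-one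
Conditions: Pd(dba)2 (cat.), P(t-Bu)3 (cat.), ZnF2, excess 24, DMF, 80 °C
Reagents that add atoms: none
Why: The palladium-catalysed alpha-arylation of the trimethylsilyl enolate of an imide, activated by ZnF2, needs no strong base, so the lactone, the free alcohol and all stereocentres should survive.

Step 15
Reactants: 25 N-arylacetyl oxazolidinone from step 14; 7 4-(benzyloxy)-3-methoxybenzaldehyde
Product: 27 anti-aldol adduct of 25 in which the acyl chain has become (2R,3S)-3-[4-(benzyloxy)-3-methoxyphenyl]-3-hydroxy-2-arylpropanoyl, via bis-silyl ether 26 (not isolated)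
Conditions: MgCl2 (cat.), Et3N, TMSCl, EtOAc, 23 °C; then PPTS, MeOH, 0 °C
Reagents that add atoms: chlorotrimethylsilane, C[Si](C)(C)Cl (adds only the silyl groups of 26, which the work-up removes again)
Why: In this magnesium-halide-catalysed anti-aldol reaction of an N-acyloxazolidinone (Evans anti-aldol), soft enolisation touches only the imide, the chelated (Z)-enolate is attacked on the face away from the auxiliary benzyl group (this sets the aryl-bearing carbon), the boat-like transition state gives the anti carbinol, and silylation makes the addition irreversible.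

Step 16
Reactants: 27 anti-aldol adduct from step 15
Product: 28 tri-O-benzyl ether of the target
Conditions: NaBH4, THF/H2O, 0 to 23 °C
Reagents that add atoms: none
Why: NaBH4 in wet THF reduces the activated exocyclic imide carbonyl to CH2OH and releases the auxiliary, while the hindered disubstituted lactone reacts much more slowly and neither new stereocentre is enolised.

Step 17
Reactants: 28 tri-O-benzyl ether of the target
Product: 29 CNP0199264.1 (target)
Conditions: H2 (1 atm), Pd/C, EtOAc/EtOH, 23 °C, stopped after uptake of three equivalents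
Reagents that add atoms: none
Why: Hydrogenolysis of the three aryl benzyl ethers under neutral conditions is faster than cleavage of the secondary benzylic alcohol or of the cyclic benzylic ether, and it avoids the acid or base that would cyclise or epimerise the open unit.

Compound list
1 | methyl 4-fluoro-3-methoxybenzoate | COC(=O)c1ccc(F)c(OC)c1 | starting material
2 | methyl 4-fluoro-3-methoxy-5-(pinacolboryl)benzoate | COC(=O)c1cc(OC)c(F)c(c1)B1OC(C)(C)C(C)(C)O1 | intermediate
3 | vinyl bromide | C=CBr | starting material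
4 | methyl 3-ethenyl-4-fluoro-5-methoxybenzoate | COC(=O)c1cc(OC)c(F)c(C=C)c1 | intermediate
5 | allylboronic acid pinacol ester | C=CCB1OC(C)(C)C(C)(C)O1 | starting material
6 | methyl 4-fluoro-3-methoxy-5-[(E)-3-(pinacolboryl)prop-1-enyl]benzoate | COC(=O)c1cc(OC)c(F)c(/C=C/CB2OC(C)(C)C(C)(C)O2)c1 | intermediate
7 | 4-(benzyloxy)-3-methoxybenzaldehyde | COc1cc(C=O)ccc1OCc1ccccc1 | starting material
8 | O-pinacolboryl derivative of methyl 3-[(1R,2S)-1-[4-(benzyloxy)-3-methoxyphenyl]-1-hydroxybut-3-en-2-yl]-4-fluoro-5-methoxybenzoate (anti) | COC(=O)c1cc(OC)c(F)c(c1)[C@H](C=C)[C@H](c1ccc(OCc2ccccc2)c(OC)c1)OB1OC(C)(C)C(C)(C)O1 | intermediate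
9 | methyl (2R,3S)-2-[4-(benzyloxy)-3-methoxyphenyl]-3-ethenyl-7-methoxy-2,3-dihydro-1-benzofuran-5-carboxylate (cis) | COC(=O)c1cc(OC)c2c(c1)[C@H](C=C)[C@H](c1ccc(OCc3ccccc3)c(OC)c1)O2 | intermediate
10 | [(2R,3S)-2-[4-(benzyloxy)-3-methoxyphenyl]-3-ethenyl-7-methoxy-2,3-dihydro-1-benzofuran-5-yl]methanol | OCc1cc(OC)c2c(c1)[C@H](C=C)[C@H](c1ccc(OCc3ccccc3)c(OC)c1)O2 | intermediate
11 | (2R,3S)-2-[4-(benzyloxy)-3-methoxyphenyl]-5-(bromomethyl)-3-ethenyl-7-methoxy-2,3-dihydro-1-benzofuran | BrCc1cc(OC)c2c(c1)[C@H](C=C)[C@H](c1ccc(OCc3ccccc3)c(OC)c1)O2 | intermediate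
12 | 5-bromovanillin | COc1cc(C=O)cc(Br)c1O | starting material
13 | 4-(benzyloxy)-3-bromo-5-methoxybenzaldehyde | COc1cc(C=O)cc(Br)c1OCc1ccccc1 | intermediate
14 | dimethyl succinate | COC(=O)CCC(=O)OC | starting material
15 | (3E)-4-[4-(benzyloxy)-3-bromo-5-methoxyphenyl]-3-(methoxycarbonyl)but-3-enoic acid | COC(=O)/C(CC(=O)O)=C/c1cc(OC)c(OCc2ccccc2)c(Br)c1 | intermediate
16 | (3S)-4-[4-(benzyloxy)-3-bromo-5-methoxyphenyl]-3-(methoxycarbonyl)butanoic acid | COC(=O)[C@H](CC(=O)O)Cc1cc(OC)c(OCc2ccccc2)c(Br)c1 | intermediate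
17 | (3S)-4-[4-(benzyloxy)-3-bromo-5-methoxyphenyl]-3-(hydroxymethyl)butanoic acid | OC[C@H](CC(=O)O)Cc1cc(OC)c(OCc2ccccc2)c(Br)c1 | intermediate
18 | (4S)-4-[[4-(benzyloxy)-3-bromo-5-methoxyphenyl]methyl]oxolan-2-one | COc1cc(C[C@@H]2COC(=O)C2)cc(Br)c1OCc1ccccc1 | intermediate
19 | (3S,4S)-trans-lactone with bromoaryl ring B and the cis-(2R,3S)-3-ethenyl dihydrobenzofuran | COc1cc(C[C@@H]2COC(=O)[C@H]2Cc2cc(OC)c3c(c2)[C@H](C=C)[C@H](c2ccc(OCc4ccccc4)c(OC)c2)O3)cc(Br)c1OCc1ccccc1 | intermediate
20 | as 19 but with a (2R,3S)-3-formyl group (2,3-cis) | COc1cc(C[C@@H]2COC(=O)[C@H]2Cc2cc(OC)c3c(c2)[C@H](C=O)[C@H](c2ccc(OCc4ccccc4)c(OC)c2)O3)cc(Br)c1OCc1ccccc1 | intermediate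
21 | as 19 but with a (2R,3R)-3-formyl group (2,3-trans) | COc1cc(C[C@@H]2COC(=O)[C@H]2Cc2cc(OC)c3c(c2)[C@@H](C=O)[C@H](c2ccc(OCc4ccccc4)c(OC)c2)O3)cc(Br)c1OCc1ccccc1 | intermediate
22 | as 19 but with a (2R,3S)-3-(hydroxymethyl) group (2,3-trans) | COc1cc(C[C@@H]2COC(=O)[C@H]2Cc2cc(OC)c3c(c2)[C@@H](CO)[C@H](c2ccc(OCc4ccccc4)c(OC)c2)O3)cc(Br)c1OCc1ccccc1 | intermediate
23 | (4S)-3-acetyl-4-benzyl-1,3-oxazolidin-2-one | CC(=O)N1[C@@H](Cc2ccccc2)COC1=O | starting material
24 | (4S)-4-benzyl-3-[1-(trimethylsilyloxy)ethenyl]-1,3-oxazolidin-2-one | C=C(O[Si](C)(C)C)N1[C@@H](Cc2ccccc2)COC1=O | intermediate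
25 | as 22 but with CH2C(=O)-[(4S)-4-benzyl-2-oxo-oxazolidin-3-yl] in place of Br | COc1cc(C[C@@H]2COC(=O)[C@H]2Cc2cc(OC)c3c(c2)[C@@H](CO)[C@H](c2ccc(OCc4ccccc4)c(OC)c2)O3)cc(CC(=O)N2[C@@H](Cc3ccccc3)COC2=O)c1OCc1ccccc1 | intermediate
26 | bis(trimethylsilyl) ether of 27 | COc1cc([C@@H](O[Si](C)(C)C)[C@H](C(=O)N2[C@@H](Cc3ccccc3)COC2=O)c2cc(C[C@@H]3COC(=O)[C@H]3Cc3cc(OC)c4c(c3)[C@@H](CO[Si](C)(C)C)[C@H](c3ccc(OCc5ccccc5)c(OC)c3)O4)cc(OC)c2OCc2ccccc2)ccc1OCc1ccccc1 | intermediate
27 | anti-aldol adduct, acyl chain (2R,3S), auxiliary (4S) | COc1cc([C@@H](O)[C@H](C(=O)N2[C@@H](Cc3ccccc3)COC2=O)c2cc(C[C@@H]3COC(=O)[C@H]3Cc3cc(OC)c4c(c3)[C@@H](CO)[C@H](c3ccc(OCc5ccccc5)c(OC)c3)O4)cc(OC)c2OCc2ccccc2)ccc1OCc1ccccc1 | intermediate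
28 | tri-O-benzyl ether of the target | COc1cc([C@@H](O)[C@H](CO)c2cc(C[C@@H]3COC(=O)[C@H]3Cc3cc(OC)c4c(c3)[C@@H](CO)[C@H](c3ccc(OCc5ccccc5)c(OC)c3)O4)cc(OC)c2OCc2ccccc2)ccc1OCc1ccccc1 | intermediate
29 | CNP0199264.1 | COc1cc([C@@H](O)[C@H](CO)c2cc(C[C@@H]3COC(=O)[C@H]3Cc3cc(OC)c4c(c3)[C@@H](CO)[C@H](c3ccc(O)c(OC)c3)O4)cc(OC)c2O)ccc1O | target

Total step count: 17. Longest linear sequence: 12 steps (1, 2, 3, 4, 5, 6, 11, 12, 14, 15, 16, 17).

Steps most likely to fail

Step 4.
- **What may go wrong:** Allyl transfer from an electron-poor, ortho-substituted cinnamyl boronate to an electron-rich aldehyde may be slow or poorly face-selective. After the base is added, the double bond may migrate into conjugation before the more crowded cis ring has closed.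
- **Fallback:** It sets out from 2 and comes back at 9, and it replaces the boron reagent by a catalytic allylmetal made from an alkyne. Compound 2 is brominated with CuBr2 in MeOH/H2O to methyl 3-bromo-4-fluoro-5-methoxybenzoate F1. Sonogashira coupling with propyne (PdCl2(PPh3)2, CuI, Et3N) gives methyl 4-fluoro-3-methoxy-5-(prop-1-ynyl)benzoate F2. Transfer-hydrogenative coupling of F2 with commercial 4-(benzyloxy)-3-methoxybenzyl alcohol is then run as a carbonyl anti-(alpha-aryl)allylation. The catalyst is H2Ru(CO)(PPh3)3 with 1-[2-(dicyclohexylphosphino)ferrocenyl]ethyldi-tert-butylphosphine, in the mirror-image form that gives the (1R,2S) product, and an arenesulfonic acid additive in THF at 100 °C. This gives the anti homoallylic alcohol F3. After removal of the volatiles, F3 is closed to 9 with KN(SiMe3)2 in THF in the same flask.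

Step 14.
- **What may go wrong:** Oxidative addition and transmetalation at the hindered, electron-rich aryl bromide may be sluggish. Silyl transfer from 24 to the free alcohol may use up the enolate, and the more acidic product may be arylated a second time.
- **Fallback:** It sets out from 22 and comes back at 25, and it reverses the polarity of the coupling. Miyaura borylation (Pd(dppf)Cl2, KOAc, B2pin2, dioxane, 80 °C) gives the ring B aryl pinacol boronate F4. F4 is then coupled with (4S)-4-benzyl-3-(bromoacetyl)-1,3-oxazolidin-2-one under palladium catalysis (Pd(OAc)2, P(o-tol)3, K3PO4, THF). This is the known coupling of aryl boron compounds with alpha-bromo carbonyl compounds.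

Step 15.
- **What may go wrong:** The stabilised arylacetyl enolate may give poor anti/syn or facial selectivity, and the magnesium aldolate may revert before it is silylated.
- **Fallback:** It sets out from 22, comes back at 28 and bypasses steps 14 to 16. It uses the allylboration logic of step 4, whose anti adduct has the relative configuration that the open unit needs.
  - Suzuki–Miyaura coupling of 22 with potassium vinyltrifluoroborate gives the ring B styrene F5.
  - Cross-metathesis with 5 gives the (E)-allyl boronate F6.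
  - Allylboration of 7 under (S)-TRIP catalysis gives the (1S,2R) anti homoallylic alcohol F7.
  - Ozonolysis with NaBH4 work-up at low temperature turns the vinyl group into CH2OH without epimerisation.

Further compounds
F1 | step 4 | methyl 3-bromo-4-fluoro-5-methoxybenzoate | COC(=O)c1cc(OC)c(F)c(Br)c1
F2 | step 4 | methyl 4-fluoro-3-methoxy-5-(prop-1-ynyl)benzoate | COC(=O)c1cc(OC)c(F)c(C#CC)c1
F3 | step 4 | methyl 3-[(1R,2S)-1-[4-(benzyloxy)-3-methoxyphenyl]-1-hydroxybut-3-en-2-yl]-4-fluoro-5-methoxybenzoate | COC(=O)c1cc(OC)c(F)c(c1)[C@H](C=C)[C@@H](O)c1ccc(OCc2ccccc2)c(OC)c1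
F4 | step 14 | as 22 but with a pinacolboryl group in place of Br | COc1cc(C[C@@H]2COC(=O)[C@H]2Cc2cc(OC)c3c(c2)[C@@H](CO)[C@H](c2ccc(OCc4ccccc4)c(OC)c2)O3)cc(B2OC(C)(C)C(C)(C)O2)c1OCc1ccccc1
F5 | step 15 | as 22 but with an ethenyl group in place of Br | COc1cc(C[C@@H]2COC(=O)[C@H]2Cc2cc(OC)c3c(c2)[C@@H](CO)[C@H](c2ccc(OCc4ccccc4)c(OC)c2)O3)cc(C=C)c1OCc1ccccc1
F6 | step 15 | as 22 but with an (E)-3-(pinacolboryl)prop-1-enyl group in place of Br | COc1cc(C[C@@H]2COC(=O)[C@H]2Cc2cc(OC)c3c(c2)[C@@H](CO)[C@H](c2ccc(OCc4ccccc4)c(OC)c2)O3)cc(/C=C/CB2OC(C)(C)C(C)(C)O2)c1OCc1ccccc1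
F7 | step 15 | as 28 but with an ethenyl group in place of the CH2OH of the open unit, (1S,2R), anti | COc1cc([C@@H](O)[C@H](C=C)c2cc(C[C@@H]3COC(=O)[C@H]3Cc3cc(OC)c4c(c3)[C@@H](CO)[C@H](c3ccc(OCc5ccccc5)c(OC)c3)O4)cc(OC)c2OCc2ccccc2)ccc1OCc1ccccc1
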